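**Retrosynthetic overview**
1. Numbering runs from the lactone carbonyl (C1) to the chain end (C26). The only ring, the dihydropyranone O–C1(=O)–C2=C3–C4–C5, is opened to the C5 alcohol and a (Z)-C2=C3 enoate, hence to a C3 aldehyde; it is formed last.
2. Key disconnection C14–C15. The enabling feature is that C15 is an isolated dialkyl carbinol (O on C15, CH2 at C14 and C16) and C12–C13–C14 is an unfunctionalised chain on the C11 carbinol, i.e. the allyl group of a homoallylic ether. C14 becomes the terminal CH2 of an olefin (Ni–H), and C15 a racemic 1-bromododecyl acetate (dodecanal + AcBr) whose two enantiomers give one planar α-acetoxy radical.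
3. Olefin partner C3–C14: C3–C9 with the syn C5/C7 acetonide is the commercial statin side-chain nitrile (ester = C3, nitrile = C9); C9 and C11 are added syn by two Brown allylations.
4. Ring order: 1,3-dioxane (bought, temporary) → δ-lactone in the final acid step, after one DIBAL-H operation (C3 ester → CHO, C15 acetate off) and a Still–Gennari olefination.

Key step: step 7

Assumption: nitrile 1, (+)-Ipc2B(allyl) (pentane solution, from (−)-α-pinene) and dodecanal are taken as commercial; in step 7 the ligand enantiomer is the one that leads to the (S)-ester at C15.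

**Step 1**
Reactants: 1 tert-butyl 2-[(4R,6R)-6-(cyanomethyl)-2,2-dimethyl-1,3-dioxan-4-yl]acetate
Product: 3 tert-butyl 2-[(4R,6S)-2,2-dimethyl-6-(2-oxoethyl)-1,3-dioxan-4-yl]acetate, via N-aluminio aldimine 2 (not isolated)
Conditions: DIBAL-H (1.05 equiv), toluene, −78 °C; aq. Rochelle salt, 0 °C → rt
Reagents that add atoms: water, O
Why: Partial hydride reduction of a nitrile, in which one equivalent of DIBAL-H adds once to the Lewis-basic C≡N to give an aldimine that is not reduced further at −78 °C and is hydrolysed on work-up, while the hindered tert-butyl ester is expected to react more slowly and the C5/C7 stereocentres are untouched.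

**Step 2**
Reactants: 3
Product: 5 tert-butyl 2-[(4R,6R)-6-[(2R)-2-hydroxypent-4-en-1-yl]-2,2-dimethyl-1,3-dioxan-4-yl]acetate, via borinate ester 4 (not isolated)
Conditions: (+)-Ipc2B(allyl), Et2O, −78 °C; then 3 M NaOH, 30% H2O2, 0 °C → rt
Reagents that add atoms: (+)-B-allyldiisopinocampheylborane, C=CCB([C@H]1C[C@H]2C[C@@H]([C@@H]1C)C2(C)C)[C@H]1C[C@H]2C[C@@H]([C@@H]1C)C2(C)C
Why: Brown asymmetric allylboration through a closed chair (Zimmerman–Traxler) transition state, in which the (−)-α-pinene-derived reagent should deliver allyl to the Re face of the aldehyde under reagent control and so set C9 (R), syn to the C7 oxygen.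

**Step 3**
Reactants: 5
Product: 6 tert-butyl 2-[(4R,6S)-6-[(2R)-2-(tert-butyldimethylsilyloxy)pent-4-en-1-yl]-2,2-dimethyl-1,3-dioxan-4-yl]acetate
Conditions: TBSCl, imidazole, DMF, rt
Reagents that add atoms: tert-butyldimethylsilyl chloride, CC(C)(C)[Si](C)(C)Cl
Why: Standard silylation of a secondary alcohol under mild base, which masks C9–OH for the ozonolysis and the later Ni–H step and leaves the tert-butyl ester and acetonide intact.

**Step 4**
Reactants: 6
Product: 8 tert-butyl 2-[(4R,6S)-6-[(2S)-2-(tert-butyldimethylsilyloxy)-4-oxobutyl]-2,2-dimethyl-1,3-dioxan-4-yl]acetate, via secondary ozonide 7 (not isolated)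
Conditions: O3, CH2Cl2, −78 °C; PPh3, −78 °C → rt
Reagents that add atoms: ozone, O=[O+][O-]
Why: Ozonolysis with reductive work-up cleaves the only C=C to the aldehyde one carbon shorter (C11), the ester, acetonide and silyl ether being inert and no stereocentre being touched (the descriptor at C9 changes only through CIP priorities).

**Step 5**
Reactants: 8
Product: 10 tert-butyl 2-[(4R,6S)-6-[(2R,4R)-2-(tert-butyldimethylsilyloxy)-4-hydroxyhept-6-en-1-yl]-2,2-dimethyl-1,3-dioxan-4-yl]acetate, via borinate ester 9 (not isolated)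
Conditions: (+)-Ipc2B(allyl), Et2O, −78 °C; then 3 M NaOH, 30% H2O2, 0 °C → rt
Reagents that add atoms: (+)-B-allyldiisopinocampheylborane, C=CCB([C@H]1C[C@H]2C[C@@H]([C@@H]1C)C2(C)C)[C@H]1C[C@H]2C[C@@H]([C@@H]1C)C2(C)C
Why: Second Brown allylboration with the same reagent enantiomer, which should again add to the Re face under reagent control, setting C11 (R) syn to C9 and installing the terminal olefin C13=C14.

**Step 6**
Reactants: 10
Product: 11 tert-butyl 2-[(4R,6S)-6-[(2S,4R)-2,4-bis(tert-butyldimethylsilyloxy)hept-6-en-1-yl]-2,2-dimethyl-1,3-dioxan-4-yl]acetate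
Conditions: TBSCl, imidazole, DMF, rt
Reagents that add atoms: tert-butyldimethylsilyl chloride, CC(C)(C)[Si](C)(C)Cl
Why: Silylation masks C11–OH, which would otherwise be silylated or deprotonated under the hydrosilane/phosphate conditions of the key step.

**Step 7**
Reactants: 11, 12 dodecanal
Product: 14 tert-butyl 2-[(4R,6S)-6-[(2S,4R,8S)-8-acetoxy-2,4-bis(tert-butyldimethylsilyloxy)nonadecyl]-2,2-dimethyl-1,3-dioxan-4-yl]acetate, via racemic 1-bromododecyl acetate 13 (not isolated)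
Conditions: 12, AcBr, cat. ZnBr2, CH2Cl2, 0 °C → rt, volatiles removed; then 11, NiBr2·glyme (10 mol%), chiral bis(oxazoline) ligand (12 mol%), (EtO)3SiH, K3PO4·H2O, i-Pr2O/DMA, rt
Reagents that add atoms: acetyl bromide, CC(=O)Br
Why: Dodecanal and acetyl bromide add to give the racemic 1-bromoalkyl ester 13; a chiral bis(oxazoline)–Ni–H species (from Ni(II), silane and phosphate) inserts the terminal C13=C14 olefin of 11 anti-Markovnikov to place Ni on C14, bromine abstraction from either enantiomer of 13 gives the same planar α-acetoxy C15 radical, and radical capture at the chiral alkyl–Ni followed by reductive elimination forms C14–C15. The closest known reaction type is the Ni-catalysed enantioconvergent hydroalkylation of terminal olefins with racemic 1-bromoalkyl esters, including its one-pot variant from aldehyde, acyl bromide, olefin and hydrosilane. No ring is closed. The new C15 stereocentre (S) is controlled by the ligand on nickel, with the ester carbonyl as the secondary contact, so both enantiomers of 13 are funnelled into one configuration and the distant C5–C11 centres should have no influence. The step needs linear regioselectivity without chain walking and chemoselectivity for the olefin, which 11 secures by carrying a single monosubstituted alkene and otherwise only a tert-butyl ester, an acetonide and silyl ethers, all inert to Ni–H and the phosphate base.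

**Step 8**
Reactants: 14
Product: 15 2-[(4R,6S)-6-[(2S,4R,8S)-2,4-bis(tert-butyldimethylsilyloxy)-8-hydroxynonadecyl]-2,2-dimethyl-1,3-dioxan-4-yl]acetaldehyde
Conditions: DIBAL-H (4 equiv), CH2Cl2, −78 °C; MeOH, aq. Rochelle salt
Reagents that add atoms: none
Why: DIBAL-H in excess at −78 °C should do two jobs, adding once to the tert-butyl ester to give a chelation-stabilised aluminium hemiacetal that releases the C3 aldehyde only on work-up, and reducing the acetate to free the C15 alcohol, with silyl ethers, acetonide and all stereocentres untouched.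

**Step 9**
Reactants: 15
Product: 16 methyl (2Z)-4-[(4S,6S)-6-[(2S,4R,8S)-2,4-bis(tert-butyldimethylsilyloxy)-8-hydroxynonadecyl]-2,2-dimethyl-1,3-dioxan-4-yl]but-2-enoate
Conditions: (CF3CH2O)2P(O)CH2CO2Me, KHMDS, 18-crown-6, THF, −78 °C
Reagents that add atoms: methyl 2-[bis(2,2,2-trifluoroethoxy)phosphoryl]acetate, COC(=O)CP(=O)(OCC(F)(F)F)OCC(F)(F)F
Why: Still–Gennari variant of the Horner–Wadsworth–Emmons reaction, in which the preformed potassium phosphonate adds to the aldehyde and the electron-poor phosphonate eliminates rapidly from the kinetic adduct to give the (Z)-enoate, the anion being too weakly basic to deprotonate the free C15 alcohol.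

**Step 10**
Reactants: 16
Product: 18 (6S)-6-[(2R,4R,6R,10S)-2,4,6,10-tetrahydroxyhenicosyl]-5,6-dihydro-2H-pyran-2-one, via pentahydroxy Z-enoate 17 (not isolated)
Conditions: 48% aq. HF, MeCN, 0 °C → rt
Reagents that add atoms: none
Why: Aqueous HF should cleave the acetonide and both TBS ethers, after which the C5 hydroxyl, held cis to the ester by the Z double bond, lactonises under the acidic conditions (6-exo-trig acyl substitution, loss of methanol) to the conjugated δ-lactone without touching any stereocentre.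

**Compound list**
1 | tert-butyl 2-[(4R,6R)-6-(cyanomethyl)-2,2-dimethyl-1,3-dioxan-4-yl]acetate | N#CC[C@@H]1C[C@H](CC(=O)OC(C)(C)C)OC(C)(C)O1 | starting material
2 | tert-butyl 2-[(4R,6R)-6-{2-[(diisobutylalumanyl)imino]ethyl}-2,2-dimethyl-1,3-dioxan-4-yl]acetate | CC(C)C[Al](CC(C)C)N=CC[C@@H]1C[C@H](CC(=O)OC(C)(C)C)OC(C)(C)O1 | intermediate
3 | tert-butyl 2-[(4R,6S)-2,2-dimethyl-6-(2-oxoethyl)-1,3-dioxan-4-yl]acetate | O=CC[C@@H]1C[C@H](CC(=O)OC(C)(C)C)OC(C)(C)O1 | intermediate
4 | O-diisopinocampheylborinate of 5: tert-butyl 2-[(4R,6R)-6-[(2R)-2-(diisopinocampheylboryloxy)pent-4-en-1-yl]-2,2-dimethyl-1,3-dioxan-4-yl]acetate | C=CC[C@@H](OB([C@H]1C[C@H]2C[C@@H]([C@@H]1C)C2(C)C)[C@H]1C[C@H]2C[C@@H]([C@@H]1C)C2(C)C)C[C@@H]1C[C@H](CC(=O)OC(C)(C)C)OC(C)(C)O1 | intermediate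
5 | tert-butyl 2-[(4R,6R)-6-[(2R)-2-hydroxypent-4-en-1-yl]-2,2-dimethyl-1,3-dioxan-4-yl]acetate | C=CC[C@@H](O)C[C@@H]1C[C@H](CC(=O)OC(C)(C)C)OC(C)(C)O1 | intermediate
6 | tert-butyl 2-[(4R,6S)-6-[(2R)-2-(tert-butyldimethylsilyloxy)pent-4-en-1-yl]-2,2-dimethyl-1,3-dioxan-4-yl]acetate | C=CC[C@@H](O[Si](C)(C)C(C)(C)C)C[C@@H]1C[C@H](CC(=O)OC(C)(C)C)OC(C)(C)O1 | intermediate
7 | tert-butyl 2-[(4R,6S)-6-[(2S)-2-(tert-butyldimethylsilyloxy)-3-(1,2,4-trioxolan-3-yl)propyl]-2,2-dimethyl-1,3-dioxan-4-yl]acetate (mixture at the trioxolane carbon) | O1COC(O1)C[C@@H](O[Si](C)(C)C(C)(C)C)C[C@@H]2C[C@H](CC(=O)OC(C)(C)C)OC(C)(C)O2 | intermediate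
8 | tert-butyl 2-[(4R,6S)-6-[(2S)-2-(tert-butyldimethylsilyloxy)-4-oxobutyl]-2,2-dimethyl-1,3-dioxan-4-yl]acetate | O=CC[C@@H](O[Si](C)(C)C(C)(C)C)C[C@@H]1C[C@H](CC(=O)OC(C)(C)C)OC(C)(C)O1 | intermediate
9 | O-diisopinocampheylborinate of 10: tert-butyl 2-[(4R,6S)-6-[(2R,4R)-2-(tert-butyldimethylsilyloxy)-4-(diisopinocampheylboryloxy)hept-6-en-1-yl]-2,2-dimethyl-1,3-dioxan-4-yl]acetate | C=CC[C@@H](OB([C@H]1C[C@H]2C[C@@H]([C@@H]1C)C2(C)C)[C@H]1C[C@H]2C[C@@H]([C@@H]1C)C2(C)C)C[C@@H](O[Si](C)(C)C(C)(C)C)C[C@@H]1C[C@H](CC(=O)OC(C)(C)C)OC(C)(C)O1 | intermediate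
10 | tert-butyl 2-[(4R,6S)-6-[(2R,4R)-2-(tert-butyldimethylsilyloxy)-4-hydroxyhept-6-en-1-yl]-2,2-dimethyl-1,3-dioxan-4-yl]acetate | C=CC[C@@H](O)C[C@@H](O[Si](C)(C)C(C)(C)C)C[C@@H]1C[C@H](CC(=O)OC(C)(C)C)OC(C)(C)O1 | intermediate
11 | tert-butyl 2-[(4R,6S)-6-[(2S,4R)-2,4-bis(tert-butyldimethylsilyloxy)hept-6-en-1-yl]-2,2-dimethyl-1,3-dioxan-4-yl]acetate | C=CC[C@@H](O[Si](C)(C)C(C)(C)C)C[C@@H](O[Si](C)(C)C(C)(C)C)C[C@@H]1C[C@H](CC(=O)OC(C)(C)C)OC(C)(C)O1 | intermediate
12 | dodecanal | CCCCCCCCCCCC=O | starting material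
13 | rac-1-bromododecyl acetate | CCCCCCCCCCCC(Br)OC(C)=O | intermediate
14 | tert-butyl 2-[(4R,6S)-6-[(2S,4R,8S)-8-acetoxy-2,4-bis(tert-butyldimethylsilyloxy)nonadecyl]-2,2-dimethyl-1,3-dioxan-4-yl]acetate | CCCCCCCCCCC[C@H](OC(C)=O)CCC[C@@H](O[Si](C)(C)C(C)(C)C)C[C@@H](O[Si](C)(C)C(C)(C)C)C[C@@H]1C[C@H](CC(=O)OC(C)(C)C)OC(C)(C)O1 | intermediate
15 | 2-[(4R,6S)-6-[(2S,4R,8S)-2,4-bis(tert-butyldimethylsilyloxy)-8-hydroxynonadecyl]-2,2-dimethyl-1,3-dioxan-4-yl]acetaldehyde | CCCCCCCCCCC[C@H](O)CCC[C@@H](O[Si](C)(C)C(C)(C)C)C[C@@H](O[Si](C)(C)C(C)(C)C)C[C@@H]1C[C@H](CC=O)OC(C)(C)O1 | intermediate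
16 | methyl (2Z)-4-[(4S,6S)-6-[(2S,4R,8S)-2,4-bis(tert-butyldimethylsilyloxy)-8-hydroxynonadecyl]-2,2-dimethyl-1,3-dioxan-4-yl]but-2-enoate | CCCCCCCCCCC[C@H](O)CCC[C@@H](O[Si](C)(C)C(C)(C)C)C[C@@H](O[Si](C)(C)C(C)(C)C)C[C@@H]1C[C@H](C/C=C\C(=O)OC)OC(C)(C)O1 | intermediate
17 | methyl (2Z,5S,7S,9R,11R,15S)-5,7,9,11,15-pentahydroxyhexacos-2-enoate | CCCCCCCCCCC[C@H](O)CCC[C@@H](O)C[C@@H](O)C[C@@H](O)C[C@@H](O)C/C=C\C(=O)OC | intermediate
18 | (6S)-6-[(2R,4R,6R,10S)-2,4,6,10-tetrahydroxyhenicosyl]-5,6-dihydro-2H-pyran-2-one | CCCCCCCCCCC[C@H](O)CCC[C@@H](O)C[C@@H](O)C[C@@H](O)C[C@@H]1CC=CC(=O)O1 | target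

**Count and risks**
Total step count: 10. Longest linear sequence: 10 steps (1 → 18); dodecanal 12 enters at step 7.

Steps most likely to fail:

Step 7. Olefin insertion may be slow at the hindered, poly-oxygenated olefin, catalyst control at C15 may erode, and the bromo ester may decompose or release HBr that attacks the acetonide. The fallback sets out from 11 and 12 and comes back at 14, joining the halves by metathesis instead. Vinylmagnesium bromide should add to 12 to give racemic tetradec-1-en-3-ol F1. Lipase-catalysed acylative kinetic resolution (CAL-B, vinyl acetate), which by the Kazlauskas rule should acetylate the (S)-alcohol, gives (S)-tetradec-1-en-3-yl acetate F2. Cross-metathesis of F2 with 11 (Hoveyda–Grubbs II, CH2Cl2, 40 °C) should give the C13=C14 (E)-alkene analogue of 14 F3. Hydrogenation (H2, Rh/Al2O3, EtOAc, chosen to avoid allylic C–O hydrogenolysis) returns to 14.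

Step 8. The C3 hemiacetal may collapse and be over-reduced to the primary alcohol, or the tert-butyl ester may react incompletely while the acetate is already cleaved. The fallback sets out from 14 and comes back at 15. Exhaustive reduction (LiAlH4, THF, 0 °C) should give the diol 2-[(4S,6S)-6-[(2S,4R,8S)-2,4-bis(tert-butyldimethylsilyloxy)-8-hydroxynonadecyl]-2,2-dimethyl-1,3-dioxan-4-yl]ethan-1-ol F4. Chemoselective oxidation of the primary alcohol in the presence of the secondary C15 alcohol (TEMPO, PhI(OAc)2, CH2Cl2, rt) returns to 15.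

Step 9. Z-selectivity may erode, and base may trigger β-elimination of the dioxane oxygen from the β-alkoxy aldehyde. The fallback sets out from 15 and comes back at 18, making the cis double bond by alkyne semi-reduction. Ohira–Bestmann homologation (dimethyl 1-diazo-2-oxopropylphosphonate, K2CO3, MeOH) should give the prop-2-ynyl analogue of 15 F5. Double deprotonation (n-BuLi, 2.2 equiv, THF, −78 °C) and CO2 quench should give the but-2-ynoic acid F6. Lindlar semi-hydrogenation (H2, Pd/CaCO3/Pb, quinoline) should give the (Z)-but-2-enoic acid F7. The conditions of step 10 then deprotect and lactonise the hydroxy acid to 18.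

**Further compounds**
F1 | step 7 | rac-tetradec-1-en-3-ol | CCCCCCCCCCCC(O)C=C
F2 | step 7 | (S)-tetradec-1-en-3-yl acetate | CCCCCCCCCCC[C@H](OC(C)=O)C=C
F3 | step 7 | tert-butyl 2-[(4R,6S)-6-[(2S,4R,6E,8S)-8-acetoxy-2,4-bis(tert-butyldimethylsilyloxy)nonadec-6-en-1-yl]-2,2-dimethyl-1,3-dioxan-4-yl]acetate | CCCCCCCCCCC[C@H](OC(C)=O)/C=C/C[C@@H](O[Si](C)(C)C(C)(C)C)C[C@@H](O[Si](C)(C)C(C)(C)C)C[C@@H]1C[C@H](CC(=O)OC(C)(C)C)OC(C)(C)O1
F4 | step 8 | 2-[(4S,6S)-6-[(2S,4R,8S)-2,4-bis(tert-butyldimethylsilyloxy)-8-hydroxynonadecyl]-2,2-dimethyl-1,3-dioxan-4-yl]ethan-1-ol | CCCCCCCCCCC[C@H](O)CCC[C@@H](O[Si](C)(C)C(C)(C)C)C[C@@H](O[Si](C)(C)C(C)(C)C)C[C@@H]1C[C@H](CCO)OC(C)(C)O1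
F5 | step 9 | prop-2-ynyl analogue of 15 (CH2C≡CH in place of CH2CHO, all stereocentres as in 15) | CCCCCCCCCCC[C@H](O)CCC[C@@H](O[Si](C)(C)C(C)(C)C)C[C@@H](O[Si](C)(C)C(C)(C)C)C[C@@H]1C[C@H](CC#C)OC(C)(C)O1
F6 | step 9 | but-2-ynoic acid analogue of 16 (CH2C≡C–CO2H arm, all stereocentres as in 15) | CCCCCCCCCCC[C@H](O)CCC[C@@H](O[Si](C)(C)C(C)(C)C)C[C@@H](O[Si](C)(C)C(C)(C)C)C[C@@H]1C[C@H](CC#CC(=O)O)OC(C)(C)O1
F7 | step 9 | (2Z)-but-2-enoic acid corresponding to ester 16 | CCCCCCCCCCC[C@H](O)CCC[C@@H](O[Si](C)(C)C(C)(C)C)C[C@@H](O[Si](C)(C)C(C)(C)C)C[C@@H]1C[C@H](C/C=C\C(=O)O)OC(C)(C)O1
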